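## Retrosynthetic overview
1. The target comes from its 3,7,4'-tri-O-MOM ether by one acid step. Rings A, B and C and all seven oxygens are bought as quercetin, so pyran ring D is the only ring built, and it is built last.
2. Ring D is disconnected at the O3'–C(CH3)2 bond (oxa-6π closure of an ortho-quinone methide). The same thermal cascade pushes the resident 2'-prenyl group to C6' with allyl inversion. Ring D and the 1,1-dimethylallyl group therefore both trace back to a 2'-prenyl 3'-O-(1,1-dimethylpropargyl) ether.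
3. All three C5 units enter through aryl O–C bonds: O3'–C(CH3)2C≡CH (copper catalysis), O5–CH2CH=C(CH3)2 (Williamson) and O3'–C(CH3)2CH=CH2 (palladium catalysis).
4. The 8-prenyl group comes from O5 (Claisen–Cope) and the 2'-prenyl group from O3' (ortho-Claisen), both in one flask.
5. Site selection rests on acidity-controlled 3,7,4'-tri-O-MOM protection. This leaves only the reactive 3'-OH and the sluggish, chelated 5-OH free.

Assumption: the SMILES shows no stereocentre, no stereogenic double bond and no axial descriptor. The target is therefore made as drawn, and possible slow rotation about C2–C1' is not resolved.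

## Route

Step 1
Reactants: 1 2-methylbut-3-en-2-ol
Product: 2 tert-butyl 2-methylbut-3-en-2-yl carbonate
Conditions: n-BuLi (1.05 equiv), THF, −78 to 0 °C; Boc2O (1.05 equiv), 0 °C to rt; H2O quench
Reagents that add atoms: di-tert-butyl dicarbonate, CC(C)(C)OC(=O)OC(=O)OC(C)(C)C
Why: O-acylation of a lithium alkoxide, in which the tertiary allylic alkoxide attacks a carbonyl of Boc2O, so the C–O bond of the alcohol is untouched, no allylic transposition occurs and no stereocentre is formed.

Step 2
Reactants: 3 quercetin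
Product: 4 3',5-dihydroxy-3,4',7-tris(methoxymethoxy)flavone
Conditions: MOMCl (3.1 equiv), K2CO3 (3.5 equiv), DMF, 0 °C to rt, argon
Reagents that add atoms: chloromethyl methyl ether, COCCl
Why: Williamson-type O-alkylation under acidity control, in which the three most acidic hydroxyls (7-OH, 4'-OH, 3-OH) are ionised and capped first, as in the known 3,7,4'-tribenzylation of quercetin, while 3'-OH and the carbonyl-chelated 5-OH stay free.

Step 3
Reactants: 4 3',5-dihydroxy-3,4',7-tris(methoxymethoxy)flavone; 2 tert-butyl 2-methylbut-3-en-2-yl carbonate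
Product: 5 5-hydroxy-3,4',7-tris(methoxymethoxy)-3'-(2-methylbut-3-en-2-yloxy)flavone
Conditions: Pd(PPh3)4 (5 mol %), 2 (1.3 equiv), THF, 0 °C to rt
Reagents that add atoms: none
Why: Tsuji–Trost O-allylation, in which zerovalent palladium ionises 2 with loss of CO2, the released tert-butoxide deprotonates 3'-OH, and the phenoxide attacks the more substituted terminus of the 1,1-dimethyl-π-allyl complex under kinetic control at low temperature, while the chelated 5-OH does not compete.

Step 4
Reactants: 5 5-hydroxy-3,4',7-tris(methoxymethoxy)-3'-(2-methylbut-3-en-2-yloxy)flavone; 6 prenyl bromide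
Product: 7 3,4',7-tris(methoxymethoxy)-3'-(2-methylbut-3-en-2-yloxy)-5-(3-methylbut-2-enyloxy)flavone
Conditions: 6 (1.5 equiv), K2CO3 (2 equiv), DMF, 50 °C
Reagents that add atoms: none
Why: Williamson etherification of the only remaining hydroxyl, where gentle heating in DMF breaks the 5-OH chelate yet stays well below the temperature at which either allyl ether rearranges.

Step 5
Reactants: 7 3,4',7-tris(methoxymethoxy)-3'-(2-methylbut-3-en-2-yloxy)-5-(3-methylbut-2-enyloxy)flavone
Product: 9 3',5-dihydroxy-3,4',7-tris(methoxymethoxy)-2',8-bis(3-methylbut-2-enyl)flavone, via ring-A-rearranged tertiary ether 8 (not isolated)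
Conditions: Eu(fod)3 (10 mol %), NaHCO3 (1 equiv), PhCl, 85 °C, 24 h, then 130 °C, 6 h
Reagents that add atoms: none
Why: Two aromatic Claisen events of known type run in sequence, first the Eu(fod)3-catalysed Claisen–Cope (para-Claisen) relay of the linear prenyl group from O5 to C8 with double inversion, then the ortho-Claisen rearrangement of the tertiary ether into the only open ortho position C2' (C4' carries OMOM), whose single inversion gives a linear prenyl group.

Step 6
Reactants: 9 3',5-dihydroxy-3,4',7-tris(methoxymethoxy)-2',8-bis(3-methylbut-2-enyl)flavone; 10 3-chloro-3-methylbut-1-yne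
Product: 11 5-hydroxy-3,4',7-tris(methoxymethoxy)-3'-(2-methylbut-3-yn-2-yloxy)-2',8-bis(3-methylbut-2-enyl)flavone
Conditions: 10 (3 equiv), CuI (5 mol %), KI (10 mol %), K2CO3 (2 equiv), acetone, 55 °C, argon
Reagents that add atoms: none
Why: Copper-catalysed propargylic etherification, in which the monovalent copper acetylide of 10 ionises to a flat allenylidene-type cation that even the di-ortho-substituted 3'-phenoxide captures at the tertiary carbon, whereas the chelated 5-OH is too poor a nucleophile.

Step 7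
Reactants: 11 5-hydroxy-3,4',7-tris(methoxymethoxy)-3'-(2-methylbut-3-yn-2-yloxy)-2',8-bis(3-methylbut-2-enyl)flavone
Product: 16 5-hydroxy-3,7-bis(methoxymethoxy)-2-[8-(methoxymethoxy)-2,2-dimethyl-6-(2-methylbut-3-en-2-yl)-2H-chromen-5-yl]-8-(3-methylbut-2-enyl)-4H-chromen-4-one, via allenyl prenyl ortho-dienone 12 (not isolated), via cross-conjugated para-dienone 13 (not isolated), via 2'-allenyl phenol 14 (not isolated), via ortho-quinone methide 15 (not isolated)
Conditions: PhNEt2 (0.05 M), 170 °C, sealed tube, argon, 8–12 h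
Reagents that add atoms: none
Why: Proposed new method: a propargyl Claisen cascade that expels an ortho-resident prenyl group, in which the [3,3] shift of the gem-dimethyl-accelerated propargyl ether can only reach substituted ortho carbons (attack at C4' is a reversible dead end) and attack at C2' gives dienone 12; the allenyl group of 12 is bound through an sp2 carbon and cannot enter a Cope shift, so only the prenyl group migrates, by [3,3] to the unsubstituted C6' with allyl inversion, giving the 1,1-dimethylallyl group of 13; the amine solvent shuttles the proton to give phenol 14, a 1,5-hydrogen shift gives the (Z)-quinone methide 15, and oxa-6π electrocyclisation forms the O3'–C(CH3)2 bond that closes ring D; the competing intramolecular Diels–Alder reaction of the allenyl dienone would have to bond at both fully substituted diene termini (C1' bearing the chromone, C4' bearing OMOM) and should be slower; the closest known reaction types are the para-Claisen (Claisen–Cope) rearrangement of 2,6-disubstituted aryl allyl ethers and the thermal aryl propargyl ether to 2H-chromene rearrangement, whose merger with transfer of a resident ortho group has not been described; the stereocentres of 12 and 13 are transient and racemic and vanish in 14.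

Step 8
Reactants: 16 tri-O-MOM ether of the target
Product: 17 3,5,7-trihydroxy-2-[8-hydroxy-2,2-dimethyl-6-(2-methylbut-3-en-2-yl)-2H-chromen-5-yl]-8-(3-methylbut-2-enyl)-4H-chromen-4-one (CNP0241222.0)
Conditions: HCl (1 M in MeOH), 40 °C, monitored closely, NaHCO3 quench
Reagents that add atoms: none
Why: Acid-catalysed acetal exchange (MOM cleavage) transfers the three CH2 units to methanol, and dilute methanolic HCl at this temperature does not protonate the prenyl, 1,1-dimethylallyl or chromene alkenes, as is routine for prenylated flavonoids.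

## Compound list
1 | 2-methylbut-3-en-2-ol | C=CC(C)(C)O | starting material
2 | tert-butyl 2-methylbut-3-en-2-yl carbonate | C=CC(C)(C)OC(=O)OC(C)(C)C | intermediate
3 | quercetin (3,3',4',5,7-pentahydroxyflavone) | Oc1ccc(cc1O)-c1oc2cc(O)cc(O)c2c(=O)c1O | starting material
4 | 3',5-dihydroxy-3,4',7-tris(methoxymethoxy)flavone | COCOc1ccc(cc1O)-c1oc2cc(OCOC)cc(O)c2c(=O)c1OCOC | intermediate
5 | 5-hydroxy-3,4',7-tris(methoxymethoxy)-3'-(2-methylbut-3-en-2-yloxy)flavone | COCOc1ccc(cc1OC(C)(C)C=C)-c1oc2cc(OCOC)cc(O)c2c(=O)c1OCOC | intermediate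
6 | prenyl bromide (1-bromo-3-methylbut-2-ene) | CC(C)=CCBr | starting material
7 | 3,4',7-tris(methoxymethoxy)-3'-(2-methylbut-3-en-2-yloxy)-5-(3-methylbut-2-enyloxy)flavone | COCOc1ccc(cc1OC(C)(C)C=C)-c1oc2cc(OCOC)cc(OCC=C(C)C)c2c(=O)c1OCOC | intermediate
8 | 5-hydroxy-3,4',7-tris(methoxymethoxy)-3'-(2-methylbut-3-en-2-yloxy)-8-(3-methylbut-2-enyl)flavone | COCOc1ccc(cc1OC(C)(C)C=C)-c1oc2c(CC=C(C)C)c(OCOC)cc(O)c2c(=O)c1OCOC | intermediate (not isolated)
9 | 3',5-dihydroxy-3,4',7-tris(methoxymethoxy)-2',8-bis(3-methylbut-2-enyl)flavone | COCOc1ccc(c(CC=C(C)C)c1O)-c1oc2c(CC=C(C)C)c(OCOC)cc(O)c2c(=O)c1OCOC | intermediate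
10 | 3-chloro-3-methylbut-1-yne | C#CC(C)(C)Cl | starting material
11 | 5-hydroxy-3,4',7-tris(methoxymethoxy)-3'-(2-methylbut-3-yn-2-yloxy)-2',8-bis(3-methylbut-2-enyl)flavone | COCOc1ccc(c(CC=C(C)C)c1OC(C)(C)C#C)-c1oc2c(CC=C(C)C)c(OCOC)cc(O)c2c(=O)c1OCOC | intermediate
12 | ring B ortho-dienone: C3' ketone, quaternary C2' carrying prenyl and 3-methylbuta-1,2-dienyl (racemic, transient) | O=C1C(OCOC)=CC=C(c2oc3c(CC=C(C)C)c(OCOC)cc(O)c3c(=O)c2OCOC)C1(CC=C(C)C)C=C=C(C)C | intermediate (not isolated)
13 | ring B para-dienone: C3' ketone, sp3 C6' carrying H and 2-methylbut-3-en-2-yl, C2' carrying the allenyl group (racemic, transient) | O=C1C(OCOC)=CC(C(C)(C)C=C)C(c2oc3c(CC=C(C)C)c(OCOC)cc(O)c3c(=O)c2OCOC)=C1C=C=C(C)C | intermediate (not isolated)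
14 | 3'-phenol carrying 2'-(3-methylbuta-1,2-dienyl) and 6'-(2-methylbut-3-en-2-yl) | Oc1c(OCOC)cc(C(C)(C)C=C)c(-c2oc3c(CC=C(C)C)c(OCOC)cc(O)c3c(=O)c2OCOC)c1C=C=C(C)C | intermediate (not isolated)
15 | (Z)-ortho-quinone methide: C3' ketone, C2'=CH–CH=C(CH3)2 with the dienyl chain cis to the carbonyl | O=C1C(OCOC)=CC(C(C)(C)C=C)=C(c2oc3c(CC=C(C)C)c(OCOC)cc(O)c3c(=O)c2OCOC)/C1=C/C=C(C)C | intermediate (not isolated)
16 | 5-hydroxy-3,7-bis(methoxymethoxy)-2-[8-(methoxymethoxy)-2,2-dimethyl-6-(2-methylbut-3-en-2-yl)-2H-chromen-5-yl]-8-(3-methylbut-2-enyl)-4H-chromen-4-one | C=CC(C)(C)c1cc(OCOC)c2c(c1-c1oc3c(CC=C(C)C)c(OCOC)cc(O)c3c(=O)c1OCOC)C=CC(C)(C)O2 | intermediate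
17 | 3,5,7-trihydroxy-2-[8-hydroxy-2,2-dimethyl-6-(2-methylbut-3-en-2-yl)-2H-chromen-5-yl]-8-(3-methylbut-2-enyl)-4H-chromen-4-one | C=CC(C)(C)c1cc(O)c2c(c1-c1oc3c(CC=C(C)C)c(O)cc(O)c3c(=O)c1O)C=CC(C)(C)O2 | target

## Step count
Total step count: 8. Longest linear sequence: 7 (steps 2 to 8 from quercetin; the branch through step 1 is equally long).

## Steps most likely to fail

**Step 7 (the new cascade).**
- Risk: dienone 12 may undergo the intramolecular Diels–Alder reaction instead of the Cope shift.
- Risk: 12 may send the prenyl group back to oxygen and lose isoprene.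
- Risk: 11 may simply shed the propargyl group and return 9.
- The fallback uses only known chemistry. It sets out from 9 and comes back at 16.
- Tsuji–Trost O-alkylation of 9 with carbonate 2 (Pd(PPh3)4, THF, 0 °C) gives 5-hydroxy-3,4',7-tris(methoxymethoxy)-3'-(2-methylbut-3-en-2-yloxy)-2',8-bis(3-methylbut-2-enyl)flavone F1.
- Heating F1 in PhNEt2 at 160 °C triggers the classical para-Claisen rearrangement. It passes through the 2',2'-diprenyl dienone, in which either prenyl group gives the same result. The product is 3',5-dihydroxy-3,4',7-tris(methoxymethoxy)-6'-(2-methylbut-3-en-2-yl)-2',8-bis(3-methylbut-2-enyl)flavone F2.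
- DDQ (1.1 equiv, toluene, 80 °C) then dehydrogenates the ortho-prenyl phenol of F2 to its quinone methide, which closes to chromene 16.
- The 8-prenyl group has no free ortho hydroxyl, and the chelated 5-OH is deactivated.

**Step 5 (two rearrangements in one flask).**
- Risk: the tertiary ether may lose isoprene in the presence of Eu(fod)3.
- Risk: ring A may give C6/C8 mixtures during the long heating.
- The fallback decouples the two events and changes the order of O–C bond formation. It sets out from 5 and comes back at 11.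
- Plain thermal ortho-Claisen rearrangement of 5 (DMF, 120 °C) gives 3',5-dihydroxy-3,4',7-tris(methoxymethoxy)-2'-(3-methylbut-2-enyl)flavone F3.
- Copper-catalysed etherification of F3 with 10 (CuI, K2CO3, acetone) gives 5-hydroxy-3,4',7-tris(methoxymethoxy)-3'-(2-methylbut-3-yn-2-yloxy)-2'-(3-methylbut-2-enyl)flavone F4.
- Williamson reaction of F4 with 6 gives 3,4',7-tris(methoxymethoxy)-3'-(2-methylbut-3-yn-2-yloxy)-5-(3-methylbut-2-enyloxy)-2'-(3-methylbut-2-enyl)flavone F5.
- The Eu(fod)3-catalysed Claisen–Cope relay on F5 at 85 °C, far below the onset of the propargyl Claisen reaction, delivers 11.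

**Step 2 (three of five hydroxyls in one operation).**
- Risk: di-, tri- and tetra-MOM mixtures form and are costly to separate.
- The fallback differentiates the catechol by a ketal instead of by acidity. It sets out from 3 and comes back at 4.
- Quercetin and dichlorodiphenylmethane (Ph2O, 175 °C) give 2-(2,2-diphenyl-1,3-benzodioxol-5-yl)-3,5,7-trihydroxychromen-4-one F6.
- MOMCl (2.2 equiv) with K2CO3 in acetone gives 2-(2,2-diphenyl-1,3-benzodioxol-5-yl)-5-hydroxy-3,7-bis(methoxymethoxy)chromen-4-one F7.
- Hydrogenolysis of F7 (H2, Pd/C, THF–EtOH) gives 3',4',5-trihydroxy-3,7-bis(methoxymethoxy)flavone F8.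
- One equivalent of MOMCl with K2CO3 in DMF caps the more acidic 4'-OH, following the known 4'-selective alkylation of this diol, and gives 4.

## Further compounds
F1 | step 7 | 5-hydroxy-3,4',7-tris(methoxymethoxy)-3'-(2-methylbut-3-en-2-yloxy)-2',8-bis(3-methylbut-2-enyl)flavone | COCOc1ccc(c(CC=C(C)C)c1OC(C)(C)C=C)-c1oc2c(CC=C(C)C)c(OCOC)cc(O)c2c(=O)c1OCOC
F2 | step 7 | 3',5-dihydroxy-3,4',7-tris(methoxymethoxy)-6'-(2-methylbut-3-en-2-yl)-2',8-bis(3-methylbut-2-enyl)flavone | COCOc1cc(C(C)(C)C=C)c(c(CC=C(C)C)c1O)-c1oc2c(CC=C(C)C)c(OCOC)cc(O)c2c(=O)c1OCOC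
F3 | step 5 | 3',5-dihydroxy-3,4',7-tris(methoxymethoxy)-2'-(3-methylbut-2-enyl)flavone | COCOc1ccc(c(CC=C(C)C)c1O)-c1oc2cc(OCOC)cc(O)c2c(=O)c1OCOC
F4 | step 5 | 5-hydroxy-3,4',7-tris(methoxymethoxy)-3'-(2-methylbut-3-yn-2-yloxy)-2'-(3-methylbut-2-enyl)flavone | COCOc1ccc(c(CC=C(C)C)c1OC(C)(C)C#C)-c1oc2cc(OCOC)cc(O)c2c(=O)c1OCOC
F5 | step 5 | 3,4',7-tris(methoxymethoxy)-3'-(2-methylbut-3-yn-2-yloxy)-5-(3-methylbut-2-enyloxy)-2'-(3-methylbut-2-enyl)flavone | COCOc1ccc(c(CC=C(C)C)c1OC(C)(C)C#C)-c1oc2cc(OCOC)cc(OCC=C(C)C)c2c(=O)c1OCOC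
F6 | step 2 | 2-(2,2-diphenyl-1,3-benzodioxol-5-yl)-3,5,7-trihydroxychromen-4-one | Oc1cc(O)c2c(c1)oc(-c1ccc3c(c1)OC(c1ccccc1)(c1ccccc1)O3)c(O)c2=O
F7 | step 2 | 2-(2,2-diphenyl-1,3-benzodioxol-5-yl)-5-hydroxy-3,7-bis(methoxymethoxy)chromen-4-one | COCOc1cc(O)c2c(c1)oc(-c1ccc3c(c1)OC(c1ccccc1)(c1ccccc1)O3)c(OCOC)c2=O
F8 | step 2 | 3',4',5-trihydroxy-3,7-bis(methoxymethoxy)flavone | COCOc1cc(O)c2c(c1)oc(-c1ccc(O)c(O)c1)c(OCOC)c2=O
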